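The pyran ring C of the upper (epiafzelechin) unit is disconnected at O1–C2 and C3–C4. C4 is doubly benzylic, flanked by ring A and by C8 of the lower unit's ring D, so the O1–C8a–C4a–C4 array is a latent ortho-quinone methide. Its acid-catalysed oxa-[4+2] cycloaddition to a (Z)-styrenyl pinacolboronate, boron standing in for the C3 hydroxyl and steering C3 onto C4, builds ring C and the stereocentres C2, C3 and C4 in one operation. The precursor is an o-hydroxybenzhydrol made from C8-lithiated, perbenzylated (–)-epigallocatechin (chiral pool) and a phloroglucinol aldehyde; C–B oxidation and hydrogenolysis finish the synthesis.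

Key step: step 7

Locants: flavan numbering throughout; the upper unit is unprimed (rings A, B, C), the lower epigallocatechin unit is primed (C2', C3', C8'; aromatic ring D). The target is epiafzelechin-(4β→8)-epigallocatechin, (2R,3R,4R) in the upper unit and (2R,3R) in the lower unit.

The enantiomer of the chiral phosphoric acid that leads to the (2R,3R,4R) series is to be fixed in a first screen, and the route is written for it.

Step 1
Reactants: 1 (–)-epigallocatechin; 2 benzyl bromide
Product: 3 5,7,3',4',5'-penta-O-benzyl-(–)-epigallocatechin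
Conditions: BnBr (5.5 equiv), K2CO3, DMF, –10 °C to rt, argon
Reagents that add atoms: benzyl bromide, BrCc1ccccc1
Why: Williamson etherification under carbonate base should cap the five phenols only, leaving the less acidic C3' alcohol and both stereocentres untouched.

Step 2
Reactants: 3 5,7,3',4',5'-penta-O-benzyl-(–)-epigallocatechin; 2 benzyl bromide
Product: 4 3,5,7,3',4',5'-hexa-O-benzyl-(–)-epigallocatechin
Conditions: NaH, BnBr, n-Bu4NI (cat.), THF–DMF, 0 °C to rt
Reagents that add atoms: benzyl bromide, BrCc1ccccc1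
Why: Williamson etherification of the secondary alkoxide should proceed without epimerisation at C2', because no free phenol is left to open ring F through a quinone methide.

Step 3
Reactants: 4 3,5,7,3',4',5'-hexa-O-benzyl-(–)-epigallocatechin; 5 N-bromosuccinimide
Product: 6 8-bromo-3,5,7,3',4',5'-hexa-O-benzyl-(–)-epigallocatechin
Conditions: NBS (1.0 equiv), CH2Cl2, –78 °C
Reagents that add atoms: N-bromosuccinimide, O=C1CCC(=O)N1Br
Why: Electrophilic aromatic bromination should go to the phloroglucinol-type ring D, far more activated than the pyrogallol ether ring, and there to C8', the position known to react first in 5,7-di-O-benzyl flavan-3-ols.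

Step 4
Reactants: 7 2,4,6-trihydroxybenzaldehyde; 2 benzyl bromide
Product: 8 2,4-bis(benzyloxy)-6-hydroxybenzaldehyde
Conditions: BnBr (2.05 equiv), K2CO3, DMF, 0 °C to rt
Reagents that add atoms: benzyl bromide, BrCc1ccccc1
Why: Williamson etherification should stop at the diether because the last hydroxyl is hydrogen-bonded to the aldehyde and is the least nucleophilic.

Step 5
Reactants: 9 1-(benzyloxy)-4-ethynylbenzene; 10 pinacolborane
Product: 11 (Z)-2-[2-(4-benzyloxyphenyl)ethenyl]-4,4,5,5-tetramethyl-1,3,2-dioxaborolane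
Conditions: HBpin, [Rh(cod)Cl]2 (1.5 mol%), P(i-Pr)3 (6 mol%), Et3N, cyclohexane, rt
Reagents that add atoms: pinacolborane, CC1(C)OBOC1(C)C
Why: Rhodium-catalysed trans-hydroboration of a terminal alkyne through a rhodium vinylidene should place boron on the terminal carbon and give the (Z)-1-alkenylboronate.

Step 6
Reactants: 6 8-bromo-3,5,7,3',4',5'-hexa-O-benzyl-(–)-epigallocatechin; 8 2,4-bis(benzyloxy)-6-hydroxybenzaldehyde
Product: 14 o-hydroxybenzhydrol (both carbinol epimers), via C8'-aryllithium 12 (not isolated), via sodium phenoxide 13 (not isolated)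
Conditions: 6, n-BuLi (1.05 equiv), THF, –78 °C; then 13 (from 8, NaH, THF, 0 °C), –78 to –20 °C; aq NH4Cl
Reagents that add atoms: none
Why: Bromine–lithium exchange and 1,2-addition of the aryllithium to the salicylaldehyde, masked in the flask as its phenoxide (the usual way to o-hydroxybenzhydrols), should give the carbinol as an epimer mixture that is irrelevant because this carbon becomes sp2 in step 7.

Step 7
Reactants: 14 o-hydroxybenzhydrol; 11 (Z)-2-[2-(4-benzyloxyphenyl)ethenyl]-4,4,5,5-tetramethyl-1,3,2-dioxaborolane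
Product: 16 nona-O-benzyl 3-deoxy-3-(pinacolboryl)-epiafzelechin-(4β→8)-epigallocatechin, via o-quinone methide 15 (not isolated)
Conditions: TRIP [3,3'-bis(2,4,6-triisopropylphenyl)-1,1'-binaphthyl-2,2'-diyl hydrogen phosphate] (10 mol%, the appropriate enantiomer for 16), 11 (3 equiv), 4 Å MS, toluene, –20 °C to rt, slow addition of 14
Reagents that add atoms: none
Why: Proposed new method: the phosphoric acid ionises the doubly benzylic carbinol of 14 to the hydrogen-bonded o-quinone methide 15, whose O1=C8a–C4a=C4 heterodiene adds across C2=C3 of 11 in an asynchronous inverse-demand oxa-[4+2], the boron-bearing C3 (made nucleophilic by the para-benzyloxyphenyl donor, the cation developing at C2 being benzylic and β to boron) bonding to C4 while O1 closes on C2. The closest known reactions are the Brønsted-acid-catalysed [4+2] cycloadditions of o-hydroxybenzhydrol-derived o-quinone methides with styrenes and the biphenol-catalysed additions of alkenylboronates to o-quinone methides through the boron-bearing carbon; an alkenyl pinacolboronate that keeps its boron as the 2π partner is the untested element. Ring C closes as a six-membered ring by hetero-Diels–Alder cycloaddition, suprafacial on both partners. C2 and C3 should come out cis because the (Z)-geometry of 11 is transferred; C4 should come out trans to both because the peri 5-benzyloxy group forces the bulky ring-D aryl on C4 into the pseudoaxial position (allylic strain, as in 5-oxygenated 4-arylflavans), so that the only transition state free of a 1,3-diaxial aryl–aryl contact has the C2 aryl equatorial and boron anti to the C4 aryl. The absolute sense (4R, hence 2R and 3R in target numbering) is to be set by the chiral phosphate bound at O1, which shields one face of 15; the remote C2' and C3' centres are expected to have little influence. The step needs regioselectivity (secured by the donor aryl on C2 and the non-donating boron on C3, where an enol ether would give the 2-alkoxy-3-aryl isomer), retention of boron (non-exchangeable pinacol ester, no Lewis base) and chemoselectivity over Friedel–Crafts oligomerisation at the free C6, C8 and C6' positions (excess 11, slow addition of 14).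

Step 8
Reactants: 16 nona-O-benzyl 3-deoxy-3-(pinacolboryl)-epiafzelechin-(4β→8)-epigallocatechin; 17 hydrogen peroxide
Product: 18 5,7,4'-tri-O-benzylepiafzelechin-(4β→8)-3,5,7,3',4',5'-hexa-O-benzylepigallocatechin
Conditions: 30% aq H2O2, 2 M NaOH, THF, 0 °C to rt
Reagents that add atoms: hydrogen peroxide, OO
Why: Boronate oxidation by hydroperoxide proceeds by 1,2-migration of C3 from boron to oxygen, which is stereoretentive, so the C3 hydroxyl should stay cis to the C2 aryl and trans to the C4 aryl.

Step 9
Reactants: 18 5,7,4'-tri-O-benzylepiafzelechin-(4β→8)-3,5,7,3',4',5'-hexa-O-benzylepigallocatechin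
Product: 19 epiafzelechin-(4β→8)-epigallocatechin (CNP0290824.1)
Conditions: H2 (1 atm), Pd(OH)2/C, THF–MeOH–H2O, rt; filtration, lyophilisation
Reagents that add atoms: none
Why: Hydrogenolysis should remove all nine benzyl ethers while the interflavan C4–C8' bond and both benzylic C2–O1 ring bonds survive, as is usual for benzylated proanthocyanidins under these mild conditions.

Compound list
1 | (–)-epigallocatechin, (2R,3R)-2-(3,4,5-trihydroxyphenyl)chromane-3,5,7-triol | Oc1cc(O)c2c(c1)O[C@H](c1cc(O)c(O)c(O)c1)[C@H](O)C2 | starting material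
2 | benzyl bromide | BrCc1ccccc1 | starting material
3 | 5,7,3',4',5'-penta-O-benzyl-(–)-epigallocatechin, (2R,3R) | C(c1ccccc1)Oc1cc(OCc2ccccc2)c2c(c1)O[C@H](c1cc(OCc3ccccc3)c(OCc3ccccc3)c(OCc3ccccc3)c1)[C@H](O)C2 | intermediate
4 | 3,5,7,3',4',5'-hexa-O-benzyl-(–)-epigallocatechin, (2R,3R) | C(c1ccccc1)Oc1cc(OCc2ccccc2)c2c(c1)O[C@H](c1cc(OCc3ccccc3)c(OCc3ccccc3)c(OCc3ccccc3)c1)[C@H](OCc1ccccc1)C2 | intermediate
5 | N-bromosuccinimide | O=C1CCC(=O)N1Br | starting material
6 | 8-bromo-3,5,7,3',4',5'-hexa-O-benzyl-(–)-epigallocatechin, (2R,3R) | C(c1ccccc1)Oc1cc(OCc2ccccc2)c2c(c1Br)O[C@H](c1cc(OCc3ccccc3)c(OCc3ccccc3)c(OCc3ccccc3)c1)[C@H](OCc1ccccc1)C2 | intermediate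
7 | 2,4,6-trihydroxybenzaldehyde | O=Cc1c(O)cc(O)cc1O | starting material
8 | 2,4-bis(benzyloxy)-6-hydroxybenzaldehyde | O=Cc1c(O)cc(OCc2ccccc2)cc1OCc1ccccc1 | intermediate
9 | 1-(benzyloxy)-4-ethynylbenzene | C#Cc1ccc(OCc2ccccc2)cc1 | starting material
10 | pinacolborane | CC1(C)OBOC1(C)C | starting material
11 | (Z)-2-[2-(4-benzyloxyphenyl)ethenyl]-4,4,5,5-tetramethyl-1,3,2-dioxaborolane | CC1(C)OB(/C=C\c2ccc(OCc3ccccc3)cc2)OC1(C)C | intermediate
12 | C8'-aryllithium of 4 (8-lithio-hexa-O-benzylepigallocatechin), not isolated | C(c1ccccc1)Oc1cc(OCc2ccccc2)c2c(c1[Li])O[C@H](c1cc(OCc3ccccc3)c(OCc3ccccc3)c(OCc3ccccc3)c1)[C@H](OCc1ccccc1)C2 | intermediate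
13 | sodium 3,5-bis(benzyloxy)-2-formylphenoxide, not isolated | [Na+].[O-]c1cc(OCc2ccccc2)cc(OCc2ccccc2)c1C=O | intermediate
14 | [2,4-bis(benzyloxy)-6-hydroxyphenyl][(2R,3R)-3,5,7-tris(benzyloxy)-2-(3,4,5-tris(benzyloxy)phenyl)chroman-8-yl]methanol, both carbinol epimers | C(c1ccccc1)Oc1cc(OCc2ccccc2)c2c(c1C(O)c1c(O)cc(OCc3ccccc3)cc1OCc1ccccc1)O[C@H](c1cc(OCc3ccccc3)c(OCc3ccccc3)c(OCc3ccccc3)c1)[C@H](OCc1ccccc1)C2 | intermediate
15 | o-quinone methide from 14 (3,5-bis(benzyloxy)-6-[(hexa-O-benzylepigallocatechin-8-yl)methylidene]cyclohexa-2,4-dien-1-one), not isolated | O=C1C=C(OCc2ccccc2)C=C(OCc2ccccc2)C1=Cc1c(OCc2ccccc2)cc(OCc2ccccc2)c2c1O[C@H](c1cc(OCc3ccccc3)c(OCc3ccccc3)c(OCc3ccccc3)c1)[C@H](OCc1ccccc1)C2 | intermediate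
16 | nona-O-benzyl 3-deoxy-3-(pinacolboryl)-epiafzelechin-(4β→8)-epigallocatechin; upper unit 2,3-cis-3,4-trans with boron where the C3 oxygen will be (CIP 2S,3R,4R, the change at C2 being formal because boron ranks below carbon); lower unit 2R,3R | C(c1ccccc1)Oc1ccc([C@H]2Oc3cc(OCc4ccccc4)cc(OCc4ccccc4)c3[C@H](c3c(OCc4ccccc4)cc(OCc4ccccc4)c4c3O[C@H](c3cc(OCc5ccccc5)c(OCc5ccccc5)c(OCc5ccccc5)c3)[C@H](OCc3ccccc3)C4)[C@H]2B6OC(C)(C)C(C)(C)O6)cc1 | intermediate
17 | hydrogen peroxide | OO | starting material
18 | 5,7,4'-tri-O-benzylepiafzelechin-(4β→8)-3,5,7,3',4',5'-hexa-O-benzylepigallocatechin; upper unit 2R,3R,4R, lower unit 2R,3R | C(c1ccccc1)Oc1ccc([C@H]2Oc3cc(OCc4ccccc4)cc(OCc4ccccc4)c3[C@H](c3c(OCc4ccccc4)cc(OCc4ccccc4)c4c3O[C@H](c3cc(OCc5ccccc5)c(OCc5ccccc5)c(OCc5ccccc5)c3)[C@H](OCc3ccccc3)C4)[C@H]2O)cc1 | intermediate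
19 | epiafzelechin-(4β→8)-epigallocatechin (CNP0290824.1); upper unit 2R,3R,4R, lower unit 2R,3R | Oc1ccc([C@H]2Oc3cc(O)cc(O)c3[C@H](c3c(O)cc(O)c4c3O[C@H](c3cc(O)c(O)c(O)c3)[C@H](O)C4)[C@H]2O)cc1 | target

Total step count: 9. Longest linear sequence: 7 steps (steps 1, 2, 3, 6, 7, 8, 9).

Steps most likely to fail

1. Step 7 (proposed new method). Four processes may defeat it:
- transfer of the alkenyl group with loss of boron (ipso attack followed by deborylation), or protodeboronation of 11 by the acid;
- Friedel–Crafts self-condensation of the cation at the free phloroglucinol positions;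
- poor facial selectivity against the remote lower-unit stereocentres;
- a stepwise addition in which the C2 cation rotates before closure, eroding the (Z)-geometry and giving the 2,3-trans series.

The fallback uses known chemistry only; it gives up the cycloaddition and makes the interflavan C4–C8' bond instead. It sets out from 4. Commercial (–)-epiafzelechin F1 is benzylated on its three phenols (BnBr, K2CO3, DMF) to 5,7,4'-tri-O-benzylepiafzelechin F2. Benzylic oxidation with DDQ in the presence of ethylene glycol (CH2Cl2, rt) gives 4β-(2-hydroxyethoxy)-5,7,4'-tri-O-benzylepiafzelechin F3. TMSOTf (CH2Cl2, –78 °C) ionises F3 to the flavan-4-yl cation, which is captured by C8' of an excess of 4 trans to the C3 hydroxyl. This should give 18, where the route is rejoined before step 9.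

2. Step 6. The hindered, doubly ortho-oxygenated aryllithium may add only slowly to the phenoxide-deactivated aldehyde, so that proton transfer or rearrangement of the benzyloxy-substituted aryllithium on warming competes. The fallback replaces the in-flask phenoxide by a covalent mask that keeps the aldehyde electrophilic. It sets out from 8, which is silylated (TIPSOTf, 2,6-lutidine, CH2Cl2) to 2,4-bis(benzyloxy)-6-(triisopropylsilyloxy)benzaldehyde F4. Addition of F4 to aryllithium 12 (from 6, n-BuLi, THF, –78 °C) gives the silyl-protected benzhydrol F5. Desilylation (TBAF, AcOH, THF, 0 °C) returns to the route at 14.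

3. Step 5. Incomplete Z-selectivity, or Z-to-E isomerisation by the rhodium hydride, would be carried into step 7 as the 2,3-trans series. The fallback fixes the geometry by a syn addition instead of a vinylidene pathway. It sets out from 9, which is deprotonated (n-BuLi, THF, –78 °C) and borylated with 2-isopropoxy-4,4,5,5-tetramethyl-1,3,2-dioxaborolane to the alkynylboronate F6. Syn-hydrozirconation with Cp2Zr(H)Cl (THF, rt) and protonolysis of the carbon–zirconium bond with water should give the (Z)-alkenylboronate, returning to the route at 11.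

Further compounds
F1 | step 7 | (–)-epiafzelechin, (2R,3R), purchased | Oc1ccc([C@H]2Oc3cc(O)cc(O)c3C[C@H]2O)cc1
F2 | step 7 | 5,7,4'-tri-O-benzylepiafzelechin | C(c1ccccc1)Oc1ccc([C@H]2Oc3cc(OCc4ccccc4)cc(OCc4ccccc4)c3C[C@H]2O)cc1
F3 | step 7 | 4β-(2-hydroxyethoxy)-5,7,4'-tri-O-benzylepiafzelechin | C(c1ccccc1)Oc1ccc([C@H]2Oc3cc(OCc4ccccc4)cc(OCc4ccccc4)c3[C@H](OCCO)[C@H]2O)cc1
F4 | step 6 | 2,4-bis(benzyloxy)-6-(triisopropylsilyloxy)benzaldehyde | O=Cc1c(O[Si](C(C)C)(C(C)C)C(C)C)cc(OCc2ccccc2)cc1OCc1ccccc1
F5 | step 6 | [2,4-bis(benzyloxy)-6-(triisopropylsilyloxy)phenyl][(2R,3R)-hexa-O-benzylepigallocatechin-8-yl]methanol, both carbinol epimers | C(c1ccccc1)Oc1cc(OCc2ccccc2)c2c(c1C(O)c1c(O[Si](C(C)C)(C(C)C)C(C)C)cc(OCc3ccccc3)cc1OCc1ccccc1)O[C@H](c1cc(OCc3ccccc3)c(OCc3ccccc3)c(OCc3ccccc3)c1)[C@H](OCc1ccccc1)C2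
F6 | step 5 | 2-[(4-benzyloxyphenyl)ethynyl]-4,4,5,5-tetramethyl-1,3,2-dioxaborolane | CC1(C)OB(C#Cc2ccc(OCc3ccccc3)cc2)OC1(C)C
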